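**Plan**
1. Cuts: the Cα–CH2 bond between the lactone and ring C (enolate alkylation), C2–C3 of the dihydrobenzofuran (carbene C–H insertion), Cα–Cβ of the lactone (second carbene C–H insertion), C7'–C8' of the ring A glycerol chain (aldol), and the ArO–CH2 bonds at rings C and B (etherifications).
2. Enabling feature: C2 of the dihydrobenzofuran is an O-benzylic CH that carries guaiacyl ring D and is bound to the ring C oxygen O1. C3 sits on ring C (C3a) and bears a CH2OH that can be carried as an ester. C3 can therefore be the carbene carbon of a ring C aryldiazoacetate, and C2 the CH2 of a benzyl ether five atoms away.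
3. Fragment 1 (rings C, D): 5-bromovanillin is O-alkylated with the ring D benzylic alcohol, the bromide is exchanged for CH2CO2R, a lactamide ester and the diazo group are installed, and the oxygen five-ring is closed. Reduction and bromide exchange then give the benzyl bromide.
4. Fragment 2 (rings A, B, lactone): eugenol becomes an aryloxyacetyl imide, the aldol with O-benzylvanillin attaches ring A, C7' is inverted, and the allyl group is grown into the lactone ring.
5. Union: lactone enolate plus benzyl bromide, then fluoride, then hydrogenolysis.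
6. Stereochemistry: C2/C3 come from Rh2(S-DOSP)4 matched with an (S)-lactamide ester. C8' comes from an (R)-oxazolidinone (syn aldol) and C7' from Mitsunobu inversion (threo to erythro). Cβ comes from Rh2(4R-MPPIM)4, and Cα from attack anti to the Cβ substituent.

Key step: step 9

Assumption: the sense of induction of Rh2(S-DOSP)4 paired with the (S)-lactamide ester (2S,3S) and of Rh2(4R-MPPIM)4 (R lactone) is assigned by analogy with close substrates. If a trial shows the opposite sense, the mirror-image catalyst (and ethyl (R)-lactate in step 6) is used and nothing else changes.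

Labels: O1, C2, C3, C3a, C7a are the dihydrobenzofuran atoms. C7' (benzylic), C8' and C9' are the glycerol chain on ring A. Cα and Cβ are the lactone carbons. TBS = tert-butyldimethylsilyl, TBDPS = tert-butyldiphenylsilyl, Bn = benzyl.

**Fragment 1 (rings C and D)**

Step 1
Reactants: 1 5-bromovanillin; 2 4-benzyloxy-3-methoxybenzyl alcohol
Product: 3 3-bromo-4-[(4-benzyloxy-3-methoxyphenyl)methoxy]-5-methoxybenzaldehyde
Conditions: PPh3, DIAD, THF, 0 °C to rt
Reagents that add atoms: none
Why: Mitsunobu etherification, in which the phenol of 1 is acidified by the para aldehyde and the ortho bromine and the partner is an unhindered primary benzylic alcohol, so the ArO–CH2 bond whose CH2 becomes C2 forms under neutral conditions that spare the aldehyde.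

Step 2
Reactants: 3 aldehyde
Product: 4 {3-bromo-4-[(4-benzyloxy-3-methoxyphenyl)methoxy]-5-methoxyphenyl}methanol
Conditions: NaBH4, MeOH/THF, 0 °C
Reagents that add atoms: none
Why: Borohydride reduction of an aromatic aldehyde, which touches neither the aryl bromide nor the benzyl ethers.

Step 3
Reactants: 4 benzylic alcohol
Product: 5 TBS ether of 4
Conditions: TBSCl, imidazole, DMF, rt
Reagents that add atoms: tert-butyldimethylsilyl chloride, CC(C)(C)[Si](C)(C)Cl
Why: Standard silylation of a primary alcohol, which masks the later alkylation site through the organozinc, diazo and hydride steps.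

Step 4
Reactants: 5 aryl bromide
Product: 6 ethyl 2-{2-[(4-benzyloxy-3-methoxyphenyl)methoxy]-5-(TBSO-methyl)-3-methoxyphenyl}acetate
Conditions: BrZnCH2CO2Et (0.5 M in THF), Pd2(dba)3, XPhos, THF, 60 °C
Reagents that add atoms: (2-ethoxy-2-oxoethyl)zinc bromide, CCOC(=O)C[Zn]Br
Why: Negishi-type coupling of a Reformatsky reagent with an aryl bromide at zerovalent palladium bearing a bulky biaryl phosphine, in which the nearly neutral zinc enolate tolerates silyl and benzyl ethers and fast transmetalation leaves no time for direct arylation of ring D.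

Step 5
Reactants: 6 ethyl ester
Product: 7 2-{2-[(4-benzyloxy-3-methoxyphenyl)methoxy]-5-(TBSO-methyl)-3-methoxyphenyl}acetic acid
Conditions: LiOH, THF/MeOH/H2O, rt; then 1 M HCl to pH 4, 0 °C
Reagents that add atoms: lithium hydroxide, [Li+].[OH-]
Why: Saponification of an unhindered ethyl ester, with careful acidification so that the silyl ether stays on.

Step 6
Reactants: 8 ethyl (S)-lactate; 9 pyrrolidine
Product: 10 (S)-2-hydroxy-1-(pyrrolidin-1-yl)propan-1-one
Conditions: neat, rt to 50 °C
Reagents that add atoms: none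
Why: Aminolysis of an alpha-hydroxy ester by a nucleophilic secondary amine, which leaves the chiral-pool lactate centre untouched.

Step 7
Reactants: 7 arylacetic acid; 10 (S)-lactamide alcohol
Product: 11 (S)-1-oxo-1-(pyrrolidin-1-yl)propan-2-yl ester of 7
Conditions: EDC·HCl, DMAP, CH2Cl2, 0 °C to rt
Reagents that add atoms: none
Why: Steglich-type carbodiimide esterification, which joins the partners at the acyl carbon so that the (S) centre of 10 is retained.

Step 8
Reactants: 11 arylacetate
Product: 12 (S)-1-oxo-1-(pyrrolidin-1-yl)propan-2-yl 2-diazo-2-{2-[(4-benzyloxy-3-methoxyphenyl)methoxy]-5-(TBSO-methyl)-3-methoxyphenyl}acetate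
Conditions: p-ABSA, DBU, MeCN, 0 °C to rt
Reagents that add atoms: 4-acetamidobenzenesulfonyl azide, CC(=O)Nc1ccc(cc1)S(=O)(=O)N=[N+]=[N-]
Why: Regitz diazo transfer to a methylene group activated by both aryl and ester, the standard entry to aryldiazoacetates.

Step 9
Reactants: 12 aryldiazoacetate
Product: 13 (S)-1-oxo-1-(pyrrolidin-1-yl)propan-2-yl (2S,3S)-2-(4-benzyloxy-3-methoxyphenyl)-5-(TBSO-methyl)-7-methoxy-2,3-dihydrobenzofuran-3-carboxylate (trans)
Conditions: Rh2(S-DOSP)4 (1 mol%), CH2Cl2, slow addition of 12 at high dilution, rt, Ar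
Reagents that add atoms: none
Why: Rh2(S-DOSP)4 expels N2 from 12 and holds the future C3 as a donor-acceptor carbene on a dimer of divalent rhodium; this carbon then inserts into one C–H bond of the neighbouring ArOCH2 group through a three-centre transition state in which hydride character runs ahead of C–C bonding, so that C2–C3 forms and the catalyst is released. The closest known reaction type is the intramolecular 1,5 C–H insertion of 2-(benzyloxy)aryldiazoacetates into the benzylic ether CH2 with chiral dirhodium carboxylates, which is also known for substrates with an alkoxy group next to the ether oxygen, a 3,4-dialkoxyphenyl group and a lactamide ester. The oxygen ring closes as a five-membered ring by 1,5 insertion along the chain C3, C3a, C7a, O1, C2, the only C–H bond that the carbene can reach through an unstrained cyclic transition state. C2 is set by the choice between the two OCH2 hydrogens, which the chiral carboxylate pocket and the (S)-lactamide ester should make in a matched sense in favour of 2S, and C3 is set in the same event because ring D and the ester turn away from each other (trans, 3S), an arrangement that is also the thermodynamic one since C3 stays epimerisable beside the ester. The step needs site selectivity over the OCH2Ph, OCH3, CH2OTBS and pyrrolidine C–H bonds and over addition to the arenes, and it is secured by proximity, by the double activation of the chosen CH2 through O1 and electron-rich ring D, and by slow addition at high dilution, which holds back bimolecular reactions. As the auxiliary turns all stereoisomers into diastereomers, minor isomers can be removed by chromatography and 13 is carried on as a single stereoisomer.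

Step 10
Reactants: 13 trans ester
Product: 14 [(2S,3R)-2-(4-benzyloxy-3-methoxyphenyl)-5-(TBSO-methyl)-7-methoxy-2,3-dihydrobenzofuran-3-yl]methanol
Conditions: LiBH4, THF, 0 °C to rt
Reagents that add atoms: none
Why: Hydride reduction of the activated alpha-acyloxy-amide ester to the primary alcohol, which releases auxiliary 10, leaves its tertiary amide and the silyl ether intact, and ends the epimerisability of C3 (3R only through a change of CIP priorities).

Step 11
Reactants: 14 primary alcohol
Product: 15 TBDPS ether of 14, (2S,3R)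
Conditions: TBDPSCl, imidazole, DMF, rt
Reagents that add atoms: tert-butyldiphenylsilyl chloride, CC(C)(C)[Si](Cl)(c1ccccc1)c1ccccc1
Why: Silylation with a bulkier and more robust silyl group, so that the two CH2O sites can be told apart in step 12.

Step 12
Reactants: 15 bis-silyl ether
Product: 16 (2S,3R)-2-(4-benzyloxy-3-methoxyphenyl)-5-(bromomethyl)-3-(TBDPSO-methyl)-7-methoxy-2,3-dihydrobenzofuran (used at once)
Conditions: Ph3PBr2, CH2Cl2, 0 °C to rt
Reagents that add atoms: dibromotriphenylphosphorane, BrP(Br)(c1ccccc1)(c1ccccc1)c1ccccc1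
Why: Direct exchange of a silyl ether for bromide, in which the less hindered oxygen of the electron-rich benzylic TBS ether attacks phosphorus, bromide removes the silyl group and then displaces the alkoxyphosphonium group, while the hindered beta-branched TBDPS ether should react far more slowly.

**Fragment 2 (rings A and B, lactone)**

Step 13
Reactants: 17 eugenol
Product: 18 2-(4-allyl-2-methoxyphenoxy)acetic acid
Conditions: ClCH2CO2H, NaOH, H2O, 90 °C; then HCl
Reagents that add atoms: chloroacetic acid, OC(=O)CCl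
Why: Williamson ether synthesis with chloroacetate in aqueous base, conditions too mild to move the allyl double bond into conjugation.

Step 14
Reactants: 18 aryloxyacetic acid; 19 (R)-4-benzyloxazolidin-2-one
Product: 21 (R)-4-benzyl-3-[2-(4-allyl-2-methoxyphenoxy)acetyl]oxazolidin-2-one, via mixed pivalic anhydride 20 (not isolated)
Conditions: PivCl, Et3N, THF, -20 °C; then LiCl, 19, -20 °C to rt
Reagents that add atoms: none
Why: N-acylation of the oxazolidinone through the mixed pivalic anhydride, which is attacked at its less hindered carbonyl group.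

Step 15
Reactants: 21 imide; 22 O-benzylvanillin
Product: 25 (R)-4-benzyl-3-[(2R,3S)-2-(4-allyl-2-methoxyphenoxy)-3-(4-benzyloxy-3-methoxyphenyl)-3-hydroxypropanoyl]oxazolidin-2-one (syn adduct), via Z boron enolate 23 (not isolated), via boron aldolate 24 (not isolated)
Conditions: Bu2BOTf, i-Pr2NEt, CH2Cl2, -78 to 0 °C; 22, -78 to 0 °C; then pH 7 buffer, MeOH, 30% H2O2, 0 °C
Reagents that add atoms: none
Why: Evans syn aldol reaction, in which soft enolisation gives the Z boron enolate and a closed Zimmerman–Traxler chair on the face away from the benzyl group of the (R)-auxiliary sets C8' as in the target (S after step 16) and C7' as S (threo).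

Step 16
Reactants: 25 aldol adduct
Product: 26 (1S,2S)-2-(4-allyl-2-methoxyphenoxy)-1-(4-benzyloxy-3-methoxyphenyl)propane-1,3-diol (threo)
Conditions: NaBH4, THF/H2O, 0 °C to rt
Reagents that add atoms: none
Why: Borohydride reduction of the N-acyloxazolidinone in wet THF, which gives the 1,3-diol and frees auxiliary 19 without retro-aldol cleavage and without hydroborating the allyl group.

Step 17
Reactants: 26 diol
Product: 27 (1S,2S)-2-(4-allyl-2-methoxyphenoxy)-1-(4-benzyloxy-3-methoxyphenyl)-3-(TBSO)propan-1-ol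
Conditions: TBSCl (1.05 equiv), imidazole, CH2Cl2, 0 °C
Reagents that add atoms: tert-butyldimethylsilyl chloride, CC(C)(C)[Si](C)(C)Cl
Why: Selective silylation, since the primary C9' hydroxyl reacts much faster than the hindered secondary benzylic one.

Step 18
Reactants: 27 threo alcohol
Product: 28 (1R,2S)-2-(4-allyl-2-methoxyphenoxy)-1-(4-benzyloxy-3-methoxyphenyl)-3-(TBSO)propyl 4-nitrobenzoate (erythro)
Conditions: 4-O2NC6H4CO2H, PPh3, DIAD, toluene, -20 °C to rt
Reagents that add atoms: 4-nitrobenzoic acid, OC(=O)c1ccc(cc1)[N+](=O)[O-]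
Why: Mitsunobu inversion with an acidic carboxylic acid, known for this class of beta-aryl ether alcohols, turns C7' from S to R by SN2 displacement of the oxyphosphonium group, while the non-polar solvent and low temperature hold back ionisation and any leakage gives a separable diastereomer because C8' is untouched.

Step 19
Reactants: 28 nitrobenzoate
Product: 29 (1R,2S)-2-(4-allyl-2-methoxyphenoxy)-1-(4-benzyloxy-3-methoxyphenyl)-3-(TBSO)propan-1-ol (erythro)
Conditions: K2CO3 (0.2 equiv), MeOH/THF, rt
Reagents that add atoms: none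
Why: Base-catalysed transesterification cleaves the activated aryl ester at the acyl carbon, so C7' keeps its new configuration and the alkyl silyl ether survives.

Step 20
Reactants: 29 erythro alcohol
Product: 30 (1R,2S)-bis-TBS ether (C7'-OTBS, C9'-OTBS) with the allyl group on ring B
Conditions: TBSOTf, 2,6-lutidine, CH2Cl2, 0 °C
Reagents that add atoms: tert-butyldimethylsilyl triflate, CC(C)(C)[Si](C)(C)OS(=O)(=O)C(F)(F)F
Why: A silyl triflate with a hindered pyridine base silylates the hindered secondary benzylic alcohol without ionising it.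

Step 21
Reactants: 30 allylarene
Product: 32 3-arylpropan-1-ol (ring B–CH2CH2CH2OH, glycerol chain unchanged), via B-alkyl-9-BBN adduct 31 (not isolated)
Conditions: 9-BBN, THF, rt; then NaOH aq, 30% H2O2, 0 °C
Reagents that add atoms: hydrogen peroxide, OO
Why: Hydroboration–oxidation, in which bulky 9-BBN adds boron to the terminal carbon of the allyl group and alkaline peroxide replaces boron by hydroxyl.

Step 22
Reactants: 32 primary alcohol
Product: 33 bromoacetate of 32
Conditions: BrCH2COBr, NaHCO3, MeCN, 0 °C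
Reagents that add atoms: bromoacetyl bromide, BrCC(=O)Br
Why: Acylation of the only free hydroxyl by an acid bromide under a mild inorganic base.

Step 23
Reactants: 33 bromoacetate
Product: 34 diazoacetate of 32
Conditions: TsNHNHTs, DBU, THF, 0 °C
Reagents that add atoms: N,N'-ditosylhydrazine, Cc1ccc(cc1)S(=O)(=O)NNS(=O)(=O)c1ccc(C)cc1
Why: Known conversion of a bromoacetate into a diazoacetate by N-alkylation of ditosylhydrazine and base-induced loss of two sulfinate ions.

Step 24
Reactants: 34 diazoacetate
Product: 35 (R)-4-(4-{[(1R,2S)-1-(4-benzyloxy-3-methoxyphenyl)-1,3-bis(TBSO)propan-2-yl]oxy}-3-methoxybenzyl)dihydrofuran-2(3H)-one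
Conditions: Rh2(4R-MPPIM)4 (1 mol%), CH2Cl2, reflux, slow addition
Reagents that add atoms: none
Why: Enantioselective intramolecular carbene C–H insertion of a 3-(3,4-dialkoxyphenyl)propyl diazoacetate with a chiral dirhodium carboxamidate, a known route to beta-benzyl-gamma-butyrolactones, in which five-ring formation directs the carbene to the central CH2 of the propyl chain and the catalyst picks one of its two enantiotopic hydrogens to set Cβ as R.

**Union and deprotection**

Step 25
Reactants: 35 lactone; 16 benzyl bromide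
Product: 37 fully protected (3R,4R)-trans-dibenzylbutyrolactone (two OBn, two OTBS, one OTBDPS), via lithium enolate 36 (not isolated)
Conditions: LiN(SiMe3)2, THF, -78 °C; then 16, DMPU, -78 to -30 °C
Reagents that add atoms: none
Why: Alkylation of a gamma-butyrolactone lithium enolate by a reactive benzylic bromide, in which the electrophile approaches anti to the Cβ benzyl group and sets Cα as R (trans), the usual outcome for dibenzylbutyrolactone lignans.

Step 26
Reactants: 37 protected lactone
Product: 38 di-O-benzyl triol (C7'-OH, C9'-OH and C3-CH2OH free)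
Conditions: Bu4NF, AcOH, THF, rt to 40 °C
Reagents that add atoms: none
Why: Fluoride-driven cleavage of all three silyl ethers, buffered with acetic acid so that the lactone is neither opened nor epimerised and the benzylic C7' alcohol never meets strong acid.

Step 27
Reactants: 38 di-O-benzyl triol
Product: 39 CNP0265599.1 (target)
Conditions: H2 (1 atm), Pd/C (10%), EtOAc/EtOH, rt
Reagents that add atoms: none
Why: Hydrogenolysis of the two aryl benzyl ethers under neutral conditions at one atmosphere, where they react faster than the benzylic C7'–OH and C2–O1 bonds, gives the target.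

**Compound list**
1 | 5-bromovanillin | COc1cc(C=O)cc(Br)c1O | starting material
2 | 4-benzyloxy-3-methoxybenzyl alcohol | COc1cc(CO)ccc1OCc1ccccc1 | starting material
3 | 3-bromo-4-[(4-benzyloxy-3-methoxyphenyl)methoxy]-5-methoxybenzaldehyde | COc1cc(C=O)cc(Br)c1OCc1ccc(OCc2ccccc2)c(OC)c1 | intermediate
4 | {3-bromo-4-[(4-benzyloxy-3-methoxyphenyl)methoxy]-5-methoxyphenyl}methanol | COc1cc(CO)cc(Br)c1OCc1ccc(OCc2ccccc2)c(OC)c1 | intermediate
5 | TBS ether of 4 | COc1cc(CO[Si](C)(C)C(C)(C)C)cc(Br)c1OCc1ccc(OCc2ccccc2)c(OC)c1 | intermediate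
6 | ethyl arylacetate | CCOC(=O)Cc1cc(CO[Si](C)(C)C(C)(C)C)cc(OC)c1OCc1ccc(OCc2ccccc2)c(OC)c1 | intermediate
7 | arylacetic acid | OC(=O)Cc1cc(CO[Si](C)(C)C(C)(C)C)cc(OC)c1OCc1ccc(OCc2ccccc2)c(OC)c1 | intermediate
8 | ethyl (S)-lactate | CCOC(=O)[C@H](C)O | starting material
9 | pyrrolidine | C1CCNC1 | starting material
10 | (S)-2-hydroxy-1-(pyrrolidin-1-yl)propan-1-one | C[C@H](O)C(=O)N1CCCC1 | intermediate
11 | (S)-lactamide arylacetate | COc1cc(CO[Si](C)(C)C(C)(C)C)cc(CC(=O)O[C@@H](C)C(=O)N2CCCC2)c1OCc1ccc(OCc2ccccc2)c(OC)c1 | intermediate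
12 | (S)-lactamide aryldiazoacetate (key-step precursor) | COc1cc(CO[Si](C)(C)C(C)(C)C)cc(C(=[N+]=[N-])C(=O)O[C@@H](C)C(=O)N2CCCC2)c1OCc1ccc(OCc2ccccc2)c(OC)c1 | intermediate
13 | (S)-lactamide trans-(2S,3S)-2-aryl-2,3-dihydrobenzofuran-3-carboxylate (key-step product) | CC(C)(C)[Si](C)(C)OCc1cc(OC)c2c(c1)[C@H](C(=O)O[C@@H](C)C(=O)N1CCCC1)[C@@H](c1ccc(OCc3ccccc3)c(OC)c1)O2 | intermediate
14 | (2S,3R)-3-hydroxymethyl dihydrobenzofuran | CC(C)(C)[Si](C)(C)OCc1cc(OC)c2c(c1)[C@H](CO)[C@@H](c1ccc(OCc3ccccc3)c(OC)c1)O2 | intermediate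
15 | (2S,3R)-3-(TBDPSO-methyl)-5-(TBSO-methyl) dihydrobenzofuran | CC(C)(C)[Si](C)(C)OCc1cc(OC)c2c(c1)[C@H](CO[Si](c1ccccc1)(c1ccccc1)C(C)(C)C)[C@@H](c1ccc(OCc3ccccc3)c(OC)c1)O2 | intermediate
16 | (2S,3R)-5-(bromomethyl) dihydrobenzofuran | BrCc1cc(OC)c2c(c1)[C@H](CO[Si](c1ccccc1)(c1ccccc1)C(C)(C)C)[C@@H](c1ccc(OCc3ccccc3)c(OC)c1)O2 | intermediate
17 | eugenol | COc1cc(CC=C)ccc1O | starting material
18 | 2-(4-allyl-2-methoxyphenoxy)acetic acid | COc1cc(CC=C)ccc1OCC(=O)O | intermediate
19 | (R)-4-benzyloxazolidin-2-one | O=C1N[C@H](Cc2ccccc2)CO1 | starting material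
20 | mixed pivalic anhydride of 18 | COc1cc(CC=C)ccc1OCC(=O)OC(=O)C(C)(C)C | intermediate
21 | (R)-4-benzyl-3-(aryloxyacetyl)oxazolidin-2-one | COc1cc(CC=C)ccc1OCC(=O)N1[C@H](Cc2ccccc2)COC1=O | intermediate
22 | O-benzylvanillin | COc1cc(C=O)ccc1OCc1ccccc1 | starting material
23 | Z dibutylboron enolate of 21 | COc1cc(CC=C)ccc1O/C=C(\OB(CCCC)CCCC)N1[C@H](Cc2ccccc2)COC1=O | intermediate
24 | dibutylboron aldolate | COc1cc([C@H](OB(CCCC)CCCC)[C@H](C(=O)N2[C@H](Cc3ccccc3)COC2=O)Oc2ccc(CC=C)cc2OC)ccc1OCc1ccccc1 | intermediate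
25 | (2R,3S)-syn aldol imide | COc1cc([C@H](O)[C@H](C(=O)N2[C@H](Cc3ccccc3)COC2=O)Oc2ccc(CC=C)cc2OC)ccc1OCc1ccccc1 | intermediate
26 | (1S,2S)-threo diol | COc1cc([C@H](O)[C@H](CO)Oc2ccc(CC=C)cc2OC)ccc1OCc1ccccc1 | intermediate
27 | (1S,2S)-threo alcohol, C9'-OTBS | COc1cc([C@H](O)[C@H](CO[Si](C)(C)C(C)(C)C)Oc2ccc(CC=C)cc2OC)ccc1OCc1ccccc1 | intermediate
28 | (1R,2S)-erythro 4-nitrobenzoate | COc1cc([C@@H](OC(=O)c2ccc(cc2)[N+](=O)[O-])[C@H](CO[Si](C)(C)C(C)(C)C)Oc2ccc(CC=C)cc2OC)ccc1OCc1ccccc1 | intermediate
29 | (1R,2S)-erythro alcohol, C9'-OTBS | COc1cc([C@@H](O)[C@H](CO[Si](C)(C)C(C)(C)C)Oc2ccc(CC=C)cc2OC)ccc1OCc1ccccc1 | intermediate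
30 | (1R,2S)-bis-TBS ether, allylarene | COc1cc([C@@H](O[Si](C)(C)C(C)(C)C)[C@H](CO[Si](C)(C)C(C)(C)C)Oc2ccc(CC=C)cc2OC)ccc1OCc1ccccc1 | intermediate
31 | B-alkyl-9-BBN adduct of 30 | COc1cc([C@@H](O[Si](C)(C)C(C)(C)C)[C@H](CO[Si](C)(C)C(C)(C)C)Oc2ccc(CCCB3C4CCCC3CCC4)cc2OC)ccc1OCc1ccccc1 | intermediate
32 | 3-arylpropan-1-ol | COc1cc([C@@H](O[Si](C)(C)C(C)(C)C)[C@H](CO[Si](C)(C)C(C)(C)C)Oc2ccc(CCCO)cc2OC)ccc1OCc1ccccc1 | intermediate
33 | bromoacetate | COc1cc([C@@H](O[Si](C)(C)C(C)(C)C)[C@H](CO[Si](C)(C)C(C)(C)C)Oc2ccc(CCCOC(=O)CBr)cc2OC)ccc1OCc1ccccc1 | intermediate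
34 | diazoacetate | COc1cc([C@@H](O[Si](C)(C)C(C)(C)C)[C@H](CO[Si](C)(C)C(C)(C)C)Oc2ccc(CCCOC(=O)C=[N+]=[N-])cc2OC)ccc1OCc1ccccc1 | intermediate
35 | (R)-beta-benzyl-gamma-butyrolactone with ring A chain | COc1cc([C@@H](O[Si](C)(C)C(C)(C)C)[C@H](CO[Si](C)(C)C(C)(C)C)Oc2ccc(C[C@H]3COC(=O)C3)cc2OC)ccc1OCc1ccccc1 | intermediate
36 | lithium enolate of 35 | COc1cc([C@@H](O[Si](C)(C)C(C)(C)C)[C@H](CO[Si](C)(C)C(C)(C)C)Oc2ccc(C[C@H]3COC(O[Li])=C3)cc2OC)ccc1OCc1ccccc1 | intermediate
37 | fully protected (3R,4R)-lactone | COc1cc([C@@H](O[Si](C)(C)C(C)(C)C)[C@H](CO[Si](C)(C)C(C)(C)C)Oc2ccc(C[C@H]3COC(=O)[C@@H]3Cc3cc(OC)c4c(c3)[C@H](CO[Si](c3ccccc3)(c3ccccc3)C(C)(C)C)[C@@H](c3ccc(OCc5ccccc5)c(OC)c3)O4)cc2OC)ccc1OCc1ccccc1 | intermediate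
38 | di-O-benzyl triol | COc1cc([C@@H](O)[C@H](CO)Oc2ccc(C[C@H]3COC(=O)[C@@H]3Cc3cc(OC)c4c(c3)[C@H](CO)[C@@H](c3ccc(OCc5ccccc5)c(OC)c3)O4)cc2OC)ccc1OCc1ccccc1 | intermediate
39 | CNP0265599.1, (3R,4R)-3-{[(2S,3R)-2-(4-hydroxy-3-methoxyphenyl)-3-(hydroxymethyl)-7-methoxy-2,3-dihydrobenzofuran-5-yl]methyl}-4-(4-{[(1R,2S)-1,3-dihydroxy-1-(4-hydroxy-3-methoxyphenyl)propan-2-yl]oxy}-3-methoxybenzyl)dihydrofuran-2(3H)-one | COc1cc([C@@H](O)[C@H](CO)Oc2ccc(C[C@H]3COC(=O)[C@@H]3Cc3cc(OC)c4c(c3)[C@H](CO)[C@@H](c3ccc(O)c(OC)c3)O4)cc2OC)ccc1O | target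

**Step count**
Total step count: 27.
Longest linear sequence: 15 steps (steps 13 to 27, from eugenol).

**Steps most likely to fail**

1. Step 9 (key C–H insertion).
- What may go wrong: poor discrimination between the two OCH2 hydrogens in this crowded, doubly ortho-substituted aryl ether, erosion of the trans preference, or bimolecular insertion into the CH2OTBS group of a second molecule.
- Fallback, from 6 and back at 14: stereocontrol moves from the auxiliary–catalyst pair to a cis-selective catalyst followed by thermodynamic epimerisation.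
- Ester 6 takes the diazo group directly (p-ABSA, DBU, MeCN) to give the ethyl aryldiazoacetate F1.
- Rh2(R-PTTL)4 in toluene at low temperature belongs to a phthalimido amino acid carboxylate class known for cis-2-aryl-2,3-dihydrobenzofuran-3-carboxylates. It should close F1 to the cis-(2S,3R) ethyl ester F2, so the catalyst only has to set C2.
- NaOEt in EtOH then epimerises C3 to the trans-(2S,3S) ethyl ester F3, and LiBH4 reduces F3 to 14.
- Any remaining minor enantiomer becomes a diastereomer after step 25 and can be removed there.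

2. Step 18 (Mitsunobu inversion).
- What may go wrong: ionisation of the oxyphosphonium intermediate at the electron-rich benzylic carbon with loss of stereochemical integrity, or elimination towards the enol ether.
- Fallback, from 27 and back at 29: inversion by oxidation and chelate-controlled reduction, which replaces steps 18 and 19.
- Dess–Martin periodinane (NaHCO3, CH2Cl2) oxidises 27 to the (S)-alpha-aryloxy ketone F4.
- Zn(BH4)2 in Et2O at low temperature holds zinc between the carbonyl oxygen and the guaiacyl ether oxygens on C8'. Hydride then reaches the less hindered face of the chelate (Cram chelate model) and gives the anti, that is erythro, alcohol 29 directly.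

3. Step 24 (lactone-forming insertion).
- What may go wrong: low enantioselectivity, or competing paths of the acceptor carbene on this large substrate (addition to electron-rich ring B, carbene dimerisation, insertion at the benzylic CH2).
- Fallback, from 32 and back at 35: auxiliary-controlled enolate alkylation, which replaces steps 22 to 24.
- TEMPO/PhI(OAc)2 in aqueous MeCN oxidises 32 to the 3-arylpropanoic acid F5.
- The mixed pivalic anhydride of F5 acylates (S)-4-benzyloxazolidin-2-one to give the imide F6.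
- NaN(SiMe3)2 and tert-butyl bromoacetate at -78 °C alkylate the chelated Z enolate on the face away from the auxiliary benzyl group to give the (R)-succinate imide F7.
- LiBH4 removes the auxiliary to leave the (R)-hydroxy tert-butyl ester F8, which closes to 35 with catalytic KOt-Bu in THF.

Further compounds
F1 | step 9 | ethyl 2-diazo-2-{2-[(4-benzyloxy-3-methoxyphenyl)methoxy]-5-(TBSO-methyl)-3-methoxyphenyl}acetate | CCOC(=O)C(=[N+]=[N-])c1cc(CO[Si](C)(C)C(C)(C)C)cc(OC)c1OCc1ccc(OCc2ccccc2)c(OC)c1
F2 | step 9 | ethyl cis-(2S,3R)-2-aryl-2,3-dihydrobenzofuran-3-carboxylate | CC(C)(C)[Si](C)(C)OCc1cc(OC)c2c(c1)[C@@H](C(=O)OCC)[C@@H](c1ccc(OCc3ccccc3)c(OC)c1)O2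
F3 | step 9 | ethyl trans-(2S,3S)-2-aryl-2,3-dihydrobenzofuran-3-carboxylate | CC(C)(C)[Si](C)(C)OCc1cc(OC)c2c(c1)[C@H](C(=O)OCC)[C@@H](c1ccc(OCc3ccccc3)c(OC)c1)O2
F4 | step 18 | (S)-2-(4-allyl-2-methoxyphenoxy)-1-(4-benzyloxy-3-methoxyphenyl)-3-(TBSO)propan-1-one | COc1cc(C(=O)[C@H](CO[Si](C)(C)C(C)(C)C)Oc2ccc(CC=C)cc2OC)ccc1OCc1ccccc1
F5 | step 24 | 3-arylpropanoic acid from 32 | COc1cc([C@@H](O[Si](C)(C)C(C)(C)C)[C@H](CO[Si](C)(C)C(C)(C)C)Oc2ccc(CCC(=O)O)cc2OC)ccc1OCc1ccccc1
F6 | step 24 | (S)-4-benzyl-3-(3-arylpropanoyl)oxazolidin-2-one | COc1cc([C@@H](O[Si](C)(C)C(C)(C)C)[C@H](CO[Si](C)(C)C(C)(C)C)Oc2ccc(CCC(=O)N3[C@@H](Cc4ccccc4)COC3=O)cc2OC)ccc1OCc1ccccc1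
F7 | step 24 | tert-butyl (R)-3-(arylmethyl)-4-[(S)-4-benzyl-2-oxooxazolidin-3-yl]-4-oxobutanoate | COc1cc([C@@H](O[Si](C)(C)C(C)(C)C)[C@H](CO[Si](C)(C)C(C)(C)C)Oc2ccc(C[C@H](CC(=O)OC(C)(C)C)C(=O)N3[C@@H](Cc4ccccc4)COC3=O)cc2OC)ccc1OCc1ccccc1
F8 | step 24 | tert-butyl (R)-3-(arylmethyl)-4-hydroxybutanoate | COc1cc([C@@H](O[Si](C)(C)C(C)(C)C)[C@H](CO[Si](C)(C)C(C)(C)C)Oc2ccc(C[C@H](CC(=O)OC(C)(C)C)CO)cc2OC)ccc1OCc1ccccc1
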